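## Analysis of the target

The target 31 is an acylphloroglucinol: a 2,4,6-trihydroxyphenyl ketone whose carbonyl carbon is C1 of an unbranched C18 chain, numbered from the ketone to the methyl group. The chain carries a Z alkene at C6=C7, the only stereocentre as an (R)-carbinol at C9, an E,Z-conjugated diene at C10=C11/C12=C13 and a further Z alkene at C15=C16, so C8 and C14 are skipped methylenes. With one stereocentre there is no relative stereochemistry to manage; the task is absolute control at C9 and control of four alkene geometries (6Z, 10E, 12Z, 15Z). The C9 hydroxyl is allylic to the conjugated diene and should ionise readily under acid to a pentadienyl cation. The skipped polyene is prone to autoxidation and to isomerisation by base or radicals, and the free phloroglucinol is electron-rich, air-sensitive and nucleophilic at oxygen and carbon. The difficulty is therefore mostly one of ordering: the dienyl carbinol and the free triphenol should appear as late as possible, and C9 has to be set in a way that also fixes the neighbouring E alkene. The route rests on the segment C7–C8–C9(O)–C10=C11. Read with C7 as a carboxyl carbon, it is a β-oxygenated γ,δ-E-unsaturated acid, which is what a Claisen shift of an acetate onto the enol-ether terminus of an allyl unit delivers when the carbinol carbon of that unit is C11.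

## Retrosynthetic reasoning

31 to 30. The Z alkenes C12=C13 and C15=C16 are taken back to alkynes, so the last step is a twofold syn semihydrogenation. This places the acid-labile dienyl carbinol and the oxidation-prone skipped triene at the very end, and it makes C13–C14 a bond between two alkyne units.

30 to 29. The three phenols are masked as acetal ethers in 29. They are cleaved with acid while the chain still holds an enediyne and no conjugated diene, because the carbinol next to an enyne ionises far less readily than the one next to a diene.

29 to 25 and 26. The C13–C14 bond is cut between the terminal alkyne of 25 and the propargylic bromide 26. A copper-mediated coupling under carbonate conditions forms this sp–sp3 bond without a strong base, which a 1,4-diyne would not tolerate. The phenols must be protected at this point so that they are not alkylated by 26.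

25 to 24 to 20 and 23. The aryl–C1 bond is cut to a Weinreb amide (20) and the aryllithium 23, made by ortho-lithiation of 22, the tris-acetal of 21. This addition is placed before the skipped diyne is built, because the methylene between two alkynes would not survive an aryllithium, and after removal of the benzyl-type ether from O9, because that oxidative cleavage is cleanest with no electron-rich arene present. The silyl group on the alkyne protects the terminal C–H during the addition and is removed afterwards (24 to 25).

20 to 19 to 18 to 15 and 16. The Z alkene C6=C7 is cut by a Wittig disconnection into the β-alkoxy aldehyde 15 (C7 to C13) and the carboxylate ylide derived from salt 16 (C1 to C6). An unstabilised ylide under salt-free conditions is the most reliable source of a Z-disubstituted alkene, and the carboxyl group of 18 becomes the Weinreb amide 19.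

15 to 14 to 13. The aldehyde is the reduced form of ester 14, which is the methyl ester of acid 13. These two steps only adjust the oxidation state of C7.

13 to 10. The C8–C9 bond is cut in the sense of an ester-enolate Claisen rearrangement. The acid 13 comes from the acetate 10 of a propargylic carbinol whose allyl unit ends in an E enol ether. The forward reaction has to form C8–C9, create C9 with (R) configuration by transfer of the (S) configuration at C11, and leave C10=C11 as the E alkene. The oxygen at C9 is the enol-ether oxygen, so it arrives already protected.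

10 to 9 to 8. The acetate comes from the (S)-alcohol 9, and 9 from enantioselective reduction of the cross-conjugated ynone 8. The only stereocentre is thus installed by a catalytic reduction at a carbon (C11) that later becomes an alkene carbon.

8 to 5 and 6; 5 to 4 to 3 to 1 and 2. The ynone is cut at the carbonyl–alkyne bond into the Weinreb amide 5 and the acetylide of 6. The amide is derived through acid 4 from the β-alkoxyacrylate 3, the adduct of alcohol 2 to the propiolate 1. This addition sets the E geometry of the enol ether that the rearrangement needs, and it brings in O9.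

## Alternatives that were turned down

Alternative 1: The aromatic ring is disconnected rather than the chain: the bond between the acyl-bearing ring carbon and the neighbouring oxygenated ring carbon is cut, leading back to the open-chain 3,5,7-trioxo ester A2. In the forward step a magnesium alkoxide in its parent alcohol would form the polyenolate of A2, whose C6 attacks the ester carbon C1; the six-membered carbocycle loses a molecule of alcohol and enolises to the acylphloroglucinol A1, the 9-O-silyl ether of the target. In its favour, the arene is made last with no phenol protection, no aryllithium and no acetal cleavage, and a fluoride deprotection would finish the synthesis. Against it, A2 must already contain the complete chain with C9 and all four alkenes, so the disconnection does nothing for the stereocentre or the alkene geometries. A 3,5,7-triketo ester on such a chain would have to be made by polyanion acylation under strongly basic conditions, and the cyclisation has competing modes (aldol closure onto the C7 ketone to a resorcylate, or pyrone formation) that are hard to steer. On the end game this alternative is stronger than the chosen route, which needs an organolithium addition and an acid deprotection. The chosen strategy offers instead a defined solution for C9 and C10=C11 and a stepwise, well-precedented attachment of the arene.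

Alternative 2: The C6=C7 alkene is disconnected by ring-closing metathesis within a ten-membered lactone that ties the C1 carboxyl to O9, with C10 present as a protected hydroxymethyl group. In the forward step a ruthenium carbene catalyst of the N-heterocyclic carbene type would close the diene ester A4 to the lactone A3 with loss of a volatile alkene. In its favour, C9 comes from the chiral pool through the secondary alcohol of A4, so no asymmetric catalysis is needed. The ester tether also protects O9 and the acid together, and the ring is expected to favour the Z alkene. Against it, ten-membered rings are among the hardest to close by metathesis, since strain and oligomerisation compete, and the Z preference is not dependable. After the ring is made, the whole C10–C18 triene still has to be built from an epimerisable α-acyloxy aldehyde at C10, including the E alkene next to the stereocentre. On the source of chirality this alternative is stronger. The chosen strategy forms the C8–C9 bond, C9 and the E alkene in one step and leaves C6=C7 to an ordinary Z-selective Wittig reaction.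

Alternative 3: The C11–C12 bond between the diene and the skipped diyne is disconnected into the E-iodoalkene A6 and the diyne A7. In the forward step a zerovalent palladium catalyst with a monovalent copper co-catalyst in an amine would couple them to the dienediyne ester A5. In its favour, the route is convergent, the E geometry is fixed in A6 before the coupling, and this union has the most precedent in lipid synthesis. On convergence and precedent it is as strong as or stronger than the chosen route. Against it, A7 is volatile, and its methylene between two alkynes isomerises to allenes under the amine conditions of the coupling. A6 still needs a separate solution for C9 (typically a stoichiometric auxiliary) and a separate construction of the E-iodoalkene. The chosen strategy instead derives C9 and the E alkene together from one catalytically set carbinol and cheap two- and three-carbon building blocks, and it attaches C14–C18 under carbonate conditions that a skipped diyne tolerates.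

Key step: step 7

Assumption: in the transfer hydrogenation of 8 the silylalkynyl group is taken to occupy the catalyst site that an alkynyl group occupies in alkyl alkynyl ketones, so the (S,S)-catalyst should give (S)-9; if the alkoxyvinyl group takes that site instead, the (R,R)-catalyst is used.

## Route

Step 1
Reactants: 1 ethyl propiolate; 2 4-methoxybenzyl alcohol
Product: 3 ethyl (E)-3-[(4-methoxybenzyl)oxy]acrylate
Conditions: N-methylmorpholine (0.5 equiv), CH2Cl2, 0 °C to rt
Reagents that add atoms: none
Why: Amine-catalysed oxa-Michael addition of an alcohol to a propiolate; the alkoxide displaces the amine from the β-ammonium acrylate, and the E β-alkoxyacrylate should form as the thermodynamically preferred isomer.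

Step 2
Reactants: 3 ethyl (E)-3-[(4-methoxybenzyl)oxy]acrylate
Product: 4 (E)-3-[(4-methoxybenzyl)oxy]acrylic acid
Conditions: LiOH·H2O, THF/H2O, rt; then 1 M HCl to pH 3–4, 0 °C
Reagents that add atoms: lithium hydroxide, [Li+].[OH-]
Why: Ester saponification; the vinylogous carbonate is deactivated towards conjugate attack by hydroxide and towards enol-ether hydrolysis, so the acid should be isolable after cold, brief acidification.

Step 3
Reactants: 4 (E)-3-[(4-methoxybenzyl)oxy]acrylic acid
Product: 5 (E)-N-methoxy-N-methyl-3-[(4-methoxybenzyl)oxy]acrylamide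
Conditions: MeNHOMe·HCl, EDC·HCl, HOBt, i-Pr2NEt, CH2Cl2, 0 °C to rt
Reagents that add atoms: N,O-dimethylhydroxylamine hydrochloride, CNOC.Cl
Why: Carbodiimide amide coupling to the Weinreb amide; the weakly nucleophilic hydroxylamine should attack the activated acyl carbon rather than the β-carbon, which a direct aminolysis of ester 3 would not guarantee.

Step 4
Reactants: 5 (E)-N-methoxy-N-methyl-3-[(4-methoxybenzyl)oxy]acrylamide; 6 trimethylsilylacetylene
Product: 8 (E)-1-[(4-methoxybenzyl)oxy]-5-(trimethylsilyl)pent-1-en-4-yn-3-one, via lithium trimethylsilylacetylide 7 (not isolated)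
Conditions: 6, n-BuLi, THF, −78 °C; then 5, −78 to −30 °C; aq NH4Cl
Reagents that add atoms: none
Why: Weinreb ketone synthesis; the hard acetylide adds to the amide carbonyl and the chelated tetrahedral intermediate prevents a second addition, so the ynone should form with the E enol ether untouched.

Step 5
Reactants: 8 (E)-1-[(4-methoxybenzyl)oxy]-5-(trimethylsilyl)pent-1-en-4-yn-3-one
Product: 9 (S,E)-1-[(4-methoxybenzyl)oxy]-5-(trimethylsilyl)pent-1-en-4-yn-3-ol
Conditions: Ru[(S,S)-TsDPEN](p-cymene) (2 mol %; TsDPEN = N-tosyl-1,2-diphenylethylenediamine), i-PrOH, rt, no added base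
Reagents that add atoms: none
Why: Noyori asymmetric transfer hydrogenation of an alkynyl ketone through the six-membered metal–ligand bifunctional transition state; with the alkynyl group in the site next to the arene ligand the (S,S)-catalyst should give the (S)-carbinol, and the base-free conditions spare the ynone and the enol ether.

Step 6
Reactants: 9 (S,E)-1-[(4-methoxybenzyl)oxy]-5-(trimethylsilyl)pent-1-en-4-yn-3-ol
Product: 10 (S,E)-1-[(4-methoxybenzyl)oxy]-5-(trimethylsilyl)pent-1-en-4-yn-3-yl acetate
Conditions: Ac2O, Et3N, DMAP (5 mol %), CH2Cl2, 0 °C; chromatography on Et3N-deactivated silica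
Reagents that add atoms: acetic anhydride, CC(=O)OC(C)=O
Why: DMAP-catalysed O-acylation under basic conditions; the C–O bond at the stereocentre is not touched, so the configuration is retained, and acid is excluded because the γ-acyloxy enol ether can ionise.

Step 7
Reactants: 10 (S,E)-1-[(4-methoxybenzyl)oxy]-5-(trimethylsilyl)pent-1-en-4-yn-3-yl acetate
Product: 13 (R,E)-3-[(4-methoxybenzyl)oxy]-7-(trimethylsilyl)hept-4-en-6-ynoic acid, via silyl ketene acetal 11 (not isolated), via trimethylsilyl ester 12 (not isolated)
Conditions: LiN(i-Pr)2 (1.2 equiv), Me3SiCl/Et3N (premixed, 1.5 equiv, present during enolisation), THF, −78 °C; then −78 °C to rt; aqueous citrate buffer pH 5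
Reagents that add atoms: none
Why: Ireland–Claisen rearrangement: the acetate is enolised and O-silylated in situ to the silyl ketene acetal 11, which undergoes a concerted suprafacial [3,3]-shift in which the ketene-acetal CH2 (C8) bonds to the enol-ether carbon (C9) while the C11–O bond breaks, and the silyl ester 12 is hydrolysed to acid 13 on work-up. The closest known reaction type is the ester-enolate Claisen rearrangement of glycal esters, where the allyl terminus is likewise an enol ether and the carbinol configuration is transferred across the allyl unit. No ring is closed; one C–C bond and one stereocentre are formed. The new stereocentre C9 is controlled by the C11 stereocentre: in the chair with the alkynyl group pseudo-equatorial, C8 bonds to the face of the allyl unit from which the C11 oxygen departs, so the (S)-carbinol with an E enol ether gives (R) at C9. The same arrangement places the alkynyl group trans to C9 and so gives the E C10=C11 alkene. The step needs this E selectivity (a pseudo-axial alkynyl group would give the Z alkene together with the opposite configuration at C9) and needs the allyl unit, not the alkyne, to take part. The first is supported by the 1,3-diaxial contact between a pseudo-axial substituent and the silyloxy group, and the second by the higher barrier of the propargylic shift, the silyl group on the alkyne terminus and the accelerating alkoxy group on the allyl terminus. Because the ketene acetal terminus is an unsubstituted CH2, chair and boat arrangements lead to the same product, so only the orientation of the alkynyl group matters.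

Step 8
Reactants: 13 (R,E)-3-[(4-methoxybenzyl)oxy]-7-(trimethylsilyl)hept-4-en-6-ynoic acid
Product: 14 methyl (R,E)-3-[(4-methoxybenzyl)oxy]-7-(trimethylsilyl)hept-4-en-6-ynoate
Conditions: Me3SiCHN2 (2 M in hexanes), toluene/MeOH 4:1, 0 °C
Reagents that add atoms: (trimethylsilyl)diazomethane, C[Si](C)(C)C=[N+]=[N-]
Why: Methyl esterification with a diazomethane equivalent under neutral conditions, which should avoid base-induced β-elimination of the C9 alkoxy group.

Step 9
Reactants: 14 methyl (R,E)-3-[(4-methoxybenzyl)oxy]-7-(trimethylsilyl)hept-4-en-6-ynoate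
Product: 15 (R,E)-3-[(4-methoxybenzyl)oxy]-7-(trimethylsilyl)hept-4-en-6-ynal
Conditions: i-Bu2AlH (1.1 equiv), CH2Cl2, −78 °C; MeOH, then aqueous potassium sodium tartrate (KNaC4H4O6); used crude
Reagents that add atoms: none
Why: Partial reduction of an ester to the aldehyde; the β-alkoxy group stabilises the tetrahedral aluminium hemiacetal at −78 °C, and the silylalkyne is not hydroaluminated at this temperature.

Step 10
Reactants: 15 (R,E)-3-[(4-methoxybenzyl)oxy]-7-(trimethylsilyl)hept-4-en-6-ynal; 16 (5-carboxypentyl)triphenylphosphonium bromide
Product: 18 (6Z,9R,10E)-9-[(4-methoxybenzyl)oxy]-13-(trimethylsilyl)trideca-6,10-dien-12-ynoic acid, via carboxylate ylide 17 (not isolated)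
Conditions: 16, NaN(SiMe3)2 (2.0 equiv per 16), THF, 0 °C to rt; then 15, −78 to 0 °C; 0.5 M HCl to pH 4
Reagents that add atoms: none
Why: Wittig reaction of an unstabilised ylide under lithium-free conditions, which should give the Z alkene by kinetic formation of the cis-oxaphosphetane; exact base stoichiometry and low temperature keep the β-alkoxy aldehyde from eliminating, and C9 is not involved.

Step 11
Reactants: 18 (6Z,9R,10E)-9-[(4-methoxybenzyl)oxy]-13-(trimethylsilyl)trideca-6,10-dien-12-ynoic acid
Product: 19 (6Z,9R,10E)-N-methoxy-N-methyl-9-[(4-methoxybenzyl)oxy]-13-(trimethylsilyl)trideca-6,10-dien-12-ynamide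
Conditions: MeNHOMe·HCl, EDC·HCl, HOBt, i-Pr2NEt, CH2Cl2, 0 °C to rt
Reagents that add atoms: N,O-dimethylhydroxylamine hydrochloride, CNOC.Cl
Why: Carbodiimide coupling to the Weinreb amide; this converts the carboxyl group into an acylating group for the arene and removes the carboxylate that would otherwise be alkylated in step 16.

Step 12
Reactants: 19 (6Z,9R,10E)-N-methoxy-N-methyl-9-[(4-methoxybenzyl)oxy]-13-(trimethylsilyl)trideca-6,10-dien-12-ynamide
Product: 20 (6Z,9R,10E)-9-hydroxy-N-methoxy-N-methyl-13-(trimethylsilyl)trideca-6,10-dien-12-ynamide
Conditions: DDQ (1.3 equiv), CH2Cl2/pH 7 phosphate buffer 10:1, 0 °C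
Reagents that add atoms: none
Why: Oxidative cleavage of the 4-methoxybenzyl ether by benzylic hydride abstraction and hydrolysis of the oxocarbenium ion; it is done here because neither a skipped polyene nor an electron-rich arene is yet present, and the C9–O bond is not broken.

Step 13
Reactants: 21 phloroglucinol
Product: 22 1,3,5-tris(methoxymethoxy)benzene
Conditions: MeOCH2Cl (4.5 equiv), i-Pr2NEt (6 equiv), CH2Cl2, 0 °C to rt
Reagents that add atoms: chloromethyl methyl ether, COCCl
Why: O-alkylation of the three phenols with a hard oxocarbenium-type electrophile, which should favour oxygen over ring carbon; the acetal groups later direct the lithiation.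

Step 14
Reactants: 20 (6Z,9R,10E)-9-hydroxy-N-methoxy-N-methyl-13-(trimethylsilyl)trideca-6,10-dien-12-ynamide; 22 1,3,5-tris(methoxymethoxy)benzene
Product: 24 (6Z,9R,10E)-9-hydroxy-1-[2,4,6-tris(methoxymethoxy)phenyl]-13-(trimethylsilyl)trideca-6,10-dien-12-yn-1-one, via 2,4,6-tris(methoxymethoxy)phenyllithium 23 (not isolated)
Conditions: 22 (3.5 equiv), n-BuLi (3.2 equiv), THF, 0 °C, 1 h; then 20, −78 to −20 °C; aq NH4Cl
Reagents that add atoms: none
Why: Directed ortho-lithiation between two acetal ethers, then Weinreb ketone synthesis; the first equivalent of 23 deprotonates the C9 hydroxyl, the next adds to the amide, and the chelated tetrahedral intermediate gives the ketone only on work-up.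

Step 15
Reactants: 24 (6Z,9R,10E)-9-hydroxy-1-[2,4,6-tris(methoxymethoxy)phenyl]-13-(trimethylsilyl)trideca-6,10-dien-12-yn-1-one
Product: 25 (6Z,9R,10E)-9-hydroxy-1-[2,4,6-tris(methoxymethoxy)phenyl]trideca-6,10-dien-12-yn-1-one
Conditions: K2CO3 (0.3 equiv), MeOH, 0 °C to rt
Reagents that add atoms: none
Why: Methoxide-mediated protodesilylation of the alkynylsilane; ketone, acetals and carbinol are inert to catalytic carbonate in methanol.

Step 16
Reactants: 25 (6Z,9R,10E)-9-hydroxy-1-[2,4,6-tris(methoxymethoxy)phenyl]trideca-6,10-dien-12-yn-1-one; 26 1-bromopent-2-yne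
Product: 29 (6Z,9R,10E)-9-hydroxy-1-[2,4,6-tris(methoxymethoxy)phenyl]octadeca-6,10-dien-12,15-diyn-1-one, via 1-iodopent-2-yne 27 (not isolated), via alkynylcopper intermediate 28 (not isolated)
Conditions: CuI (1.0 equiv), NaI (1.0 equiv), Cs2CO3 (1.5 equiv), DMF, rt, argon, dark
Reagents that add atoms: none
Why: Copper-mediated sp–sp3 coupling of a terminal alkyne with a propargylic halide (skipped-diyne synthesis); the monovalent copper acetylide attacks the CH2 carbon of the iodide formed in situ, and the mild carbonate base should not isomerise the 1,4-diyne or alkylate the secondary alcohol.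

Step 17
Reactants: 29 (6Z,9R,10E)-9-hydroxy-1-[2,4,6-tris(methoxymethoxy)phenyl]octadeca-6,10-dien-12,15-diyn-1-one
Product: 30 (6Z,9R,10E)-9-hydroxy-1-(2,4,6-trihydroxyphenyl)octadeca-6,10-dien-12,15-diyn-1-one
Conditions: HCl (1.25 M in MeOH, about 10 equiv), MeOH/THF, 0 °C to rt, argon
Reagents that add atoms: none
Why: Acid-catalysed transfer of the three methoxymethyl groups to methanol; it is run before the conjugated diene exists, when C9 is flanked only by an enyne whose alkynyl group stabilises a cation far less than a vinyl group, and skipped diynes tolerate acid.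

Step 18
Reactants: 30 (6Z,9R,10E)-9-hydroxy-1-(2,4,6-trihydroxyphenyl)octadeca-6,10-dien-12,15-diyn-1-one
Product: 31 (6Z,9R,10E,12Z,15Z)-9-hydroxy-1-(2,4,6-trihydroxyphenyl)octadeca-6,10,12,15-tetraen-1-one
Conditions: H2 (1 atm), Pd/CaCO3 poisoned with Pb(OAc)2, quinoline, EtOAc/MeOH, 0 °C to rt; stopped after uptake of 2 equiv H2; argon work-up
Reagents that add atoms: none
Why: Lindlar semihydrogenation; syn delivery of hydrogen on the poisoned palladium surface should turn both alkynes into Z alkenes without touching the existing alkenes, the ketone or the arene, so the acid-labile dienyl carbinol is made in the last step.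

## Compound list

1 | ethyl propiolate | C#CC(=O)OCC | starting material
2 | 4-methoxybenzyl alcohol | COc1ccc(CO)cc1 | starting material
3 | ethyl (E)-3-[(4-methoxybenzyl)oxy]acrylate | CCOC(=O)/C=C/OCc1ccc(OC)cc1 | intermediate
4 | (E)-3-[(4-methoxybenzyl)oxy]acrylic acid | OC(=O)/C=C/OCc1ccc(OC)cc1 | intermediate
5 | (E)-N-methoxy-N-methyl-3-[(4-methoxybenzyl)oxy]acrylamide | CON(C)C(=O)/C=C/OCc1ccc(OC)cc1 | intermediate
6 | trimethylsilylacetylene | C#C[Si](C)(C)C | starting material
7 | lithium trimethylsilylacetylide | [Li]C#C[Si](C)(C)C | intermediate (not isolated)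
8 | (E)-1-[(4-methoxybenzyl)oxy]-5-(trimethylsilyl)pent-1-en-4-yn-3-one | C[Si](C)(C)C#CC(=O)/C=C/OCc1ccc(OC)cc1 | intermediate
9 | (S,E)-1-[(4-methoxybenzyl)oxy]-5-(trimethylsilyl)pent-1-en-4-yn-3-ol | O[C@@H](/C=C/OCc1ccc(OC)cc1)C#C[Si](C)(C)C | intermediate
10 | (S,E)-1-[(4-methoxybenzyl)oxy]-5-(trimethylsilyl)pent-1-en-4-yn-3-yl acetate | CC(=O)O[C@@H](/C=C/OCc1ccc(OC)cc1)C#C[Si](C)(C)C | intermediate
11 | (S,E)-1-[(4-methoxybenzyl)oxy]-5-(trimethylsilyl)pent-1-en-4-yn-3-yl 1-(trimethylsilyloxy)vinyl ether (silyl ketene acetal) | C=C(O[Si](C)(C)C)O[C@@H](/C=C/OCc1ccc(OC)cc1)C#C[Si](C)(C)C | intermediate (not isolated)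
12 | trimethylsilyl (R,E)-3-[(4-methoxybenzyl)oxy]-7-(trimethylsilyl)hept-4-en-6-ynoate | C[Si](C)(C)C#C/C=C/[C@H](OCc1ccc(OC)cc1)CC(=O)O[Si](C)(C)C | intermediate (not isolated)
13 | (R,E)-3-[(4-methoxybenzyl)oxy]-7-(trimethylsilyl)hept-4-en-6-ynoic acid | C[Si](C)(C)C#C/C=C/[C@H](OCc1ccc(OC)cc1)CC(=O)O | intermediate
14 | methyl (R,E)-3-[(4-methoxybenzyl)oxy]-7-(trimethylsilyl)hept-4-en-6-ynoate | C[Si](C)(C)C#C/C=C/[C@H](OCc1ccc(OC)cc1)CC(=O)OC | intermediate
15 | (R,E)-3-[(4-methoxybenzyl)oxy]-7-(trimethylsilyl)hept-4-en-6-ynal | C[Si](C)(C)C#C/C=C/[C@H](OCc1ccc(OC)cc1)CC=O | intermediate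
16 | (5-carboxypentyl)triphenylphosphonium bromide | OC(=O)CCCCC[P+](c1ccccc1)(c1ccccc1)c1ccccc1.[Br-] | starting material
17 | sodium 6-(triphenylphosphoranylidene)hexanoate (carboxylate ylide) | [Na+].[O-]C(=O)CCCCC=P(c1ccccc1)(c1ccccc1)c1ccccc1 | intermediate (not isolated)
18 | (6Z,9R,10E)-9-[(4-methoxybenzyl)oxy]-13-(trimethylsilyl)trideca-6,10-dien-12-ynoic acid | C[Si](C)(C)C#C/C=C/[C@H](OCc1ccc(OC)cc1)C/C=C\CCCCC(=O)O | intermediate
19 | (6Z,9R,10E)-N-methoxy-N-methyl-9-[(4-methoxybenzyl)oxy]-13-(trimethylsilyl)trideca-6,10-dien-12-ynamide | C[Si](C)(C)C#C/C=C/[C@H](OCc1ccc(OC)cc1)C/C=C\CCCCC(=O)N(C)OC | intermediate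
20 | (6Z,9R,10E)-9-hydroxy-N-methoxy-N-methyl-13-(trimethylsilyl)trideca-6,10-dien-12-ynamide | C[Si](C)(C)C#C/C=C/[C@H](O)C/C=C\CCCCC(=O)N(C)OC | intermediate
21 | phloroglucinol | Oc1cc(O)cc(O)c1 | starting material
22 | 1,3,5-tris(methoxymethoxy)benzene | COCOc1cc(OCOC)cc(OCOC)c1 | intermediate
23 | 2,4,6-tris(methoxymethoxy)phenyllithium | [Li]c1c(OCOC)cc(OCOC)cc1OCOC | intermediate (not isolated)
24 | (6Z,9R,10E)-9-hydroxy-1-[2,4,6-tris(methoxymethoxy)phenyl]-13-(trimethylsilyl)trideca-6,10-dien-12-yn-1-one | C[Si](C)(C)C#C/C=C/[C@H](O)C/C=C\CCCCC(=O)c1c(OCOC)cc(OCOC)cc1OCOC | intermediate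
25 | (6Z,9R,10E)-9-hydroxy-1-[2,4,6-tris(methoxymethoxy)phenyl]trideca-6,10-dien-12-yn-1-one | C#C/C=C/[C@H](O)C/C=C\CCCCC(=O)c1c(OCOC)cc(OCOC)cc1OCOC | intermediate
26 | 1-bromopent-2-yne | CCC#CCBr | starting material
27 | 1-iodopent-2-yne | CCC#CCI | intermediate (not isolated)
28 | alkynylcopper derivative of 25 (monovalent copper acetylide) | [Cu]C#C/C=C/[C@H](O)C/C=C\CCCCC(=O)c1c(OCOC)cc(OCOC)cc1OCOC | intermediate (not isolated)
29 | (6Z,9R,10E)-9-hydroxy-1-[2,4,6-tris(methoxymethoxy)phenyl]octadeca-6,10-dien-12,15-diyn-1-one | CCC#CCC#C/C=C/[C@H](O)C/C=C\CCCCC(=O)c1c(OCOC)cc(OCOC)cc1OCOC | intermediate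
30 | (6Z,9R,10E)-9-hydroxy-1-(2,4,6-trihydroxyphenyl)octadeca-6,10-dien-12,15-diyn-1-one | CCC#CCC#C/C=C/[C@H](O)C/C=C\CCCCC(=O)c1c(O)cc(O)cc1O | intermediate
31 | (6Z,9R,10E,12Z,15Z)-9-hydroxy-1-(2,4,6-trihydroxyphenyl)octadeca-6,10,12,15-tetraen-1-one | CC/C=C\C/C=C\C=C\[C@H](O)C/C=C\CCCCC(=O)c1c(O)cc(O)cc1O | target

## Step count and least certain steps

Total step count: 18. Longest linear sequence: 17 (steps 1 to 12 and 14 to 18; step 13 prepares the arene on a side branch).

Step 7 (key step). The most likely failure is loss of geometric control. The alkynyl group is slim, so a chair with this group pseudo-axial may compete and would give the Z alkene together with the opposite configuration at C9. The enantiomeric purity of the E product would not suffer, but material and separability would. Further risks are ionisation of the γ-acyloxy enol ether in 10, fragmentation or self-condensation of the acetate enolate before silylation, and some shift across the alkyne. The fallback leaves the rearrangement for an auxiliary-controlled acetate aldol; it sets out from 6 and returns at 14. Compound 6 is lithiated (n-BuLi, THF, −78 °C) and formylated with DMF to 3-(trimethylsilyl)propynal F1. Wittig reaction with (triphenylphosphoranylidene)acetaldehyde gives (E)-5-(trimethylsilyl)pent-2-en-4-ynal F2. The titanium enolate (TiCl4, i-Pr2NEt, CH2Cl2, −78 °C) of N-acetyl-(S)-4-isopropylthiazolidine-2-thione adds to F2 to give (R,E)-3-hydroxy-1-[(S)-4-isopropyl-2-thioxothiazolidin-3-yl]-7-(trimethylsilyl)hept-4-en-6-yn-1-one F3. The facial sense is taken from the chelated chair model, the diastereomers should be separable, and the enantiomeric auxiliary is used if the sense proves to be the reverse. Methanol and imidazole release methyl (R,E)-3-hydroxy-7-(trimethylsilyl)hept-4-en-6-ynoate F4, and 4-methoxybenzyl 2,2,2-trichloroacetimidate with catalytic Sc(OTf)3 converts F4 into 14.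

Step 5. The most likely failure is poor facial discrimination, because both substituents of ketone 8 are unsaturated and the catalyst may not tell the alkynyl from the alkoxyvinyl group. In addition, the push-pull character of the ketone may make the hydrogen transfer from i-PrOH incomplete, and the alkoxy group may exchange with the solvent. The fallback replaces asymmetric catalysis by resolution; it sets out from 8 and returns at 9. Reduction of 8 with NaBH4 in MeOH/THF at −20 °C gives the racemic alcohol (E)-1-[(4-methoxybenzyl)oxy]-5-(trimethylsilyl)pent-1-en-4-yn-3-ol F5. Kinetic resolution with Burkholderia cepacia lipase and vinyl acetate in hexane is expected to acetylate the (R)-enantiomer to (R,E)-1-[(4-methoxybenzyl)oxy]-5-(trimethylsilyl)pent-1-en-4-yn-3-yl acetate F6 and to leave (S)-9, which re-enters at step 6. If the enzyme prefers the other enantiomer, the acetate it forms is 10 itself.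

Step 17. The most likely failure is acid-promoted ionisation at C9 while the three aryl acetals are cleaved, leading to solvolysis by methanol or allylic transposition, because cleavage of aryl methoxymethyl ethers needs more acid than an allylic carbinol comfortably tolerates. The fallback changes the phenol protection to allyl ethers removed by palladium under neutral conditions; it sets out from 21 and 20 and returns at 30. Compound 21 is O-allylated (allyl bromide, K2CO3, DMF) to 1,3,5-tris(allyloxy)benzene F7 and brominated with N-bromosuccinimide to 2-bromo-1,3,5-tris(allyloxy)benzene F8. Bromine–lithium exchange (n-BuLi, THF, −78 °C) gives 2,4,6-tris(allyloxy)phenyllithium F9, which adds to 20 to give (6Z,9R,10E)-9-hydroxy-1-[2,4,6-tris(allyloxy)phenyl]-13-(trimethylsilyl)trideca-6,10-dien-12-yn-1-one F10. K2CO3 in MeOH gives the terminal alkyne (6Z,9R,10E)-9-hydroxy-1-[2,4,6-tris(allyloxy)phenyl]trideca-6,10-dien-12-yn-1-one F11. Coupling with 26 as in step 16 gives (6Z,9R,10E)-9-hydroxy-1-[2,4,6-tris(allyloxy)phenyl]octadeca-6,10-dien-12,15-diyn-1-one F12, and Pd(PPh3)4 with morpholine in THF transfers the three allyl groups to the amine and gives 30.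

Step 18. The most likely failure is over-reduction or incomplete reduction when two alkynes of different reactivity (one conjugated, one isolated) are hydrogenated together, giving by-products that are hard to separate from a final product; geometric isomerisation on the catalyst is a further risk. The fallback brings in C15=C16 as a preformed Z alkene and reduces only the conjugated alkyne with a reagent that cannot over-reduce; it sets out from 25 and returns at 31. Compound 25 is coupled with (Z)-1-bromopent-2-ene (CuI, NaI, Cs2CO3, DMF) to (6Z,9R,10E,15Z)-9-hydroxy-1-[2,4,6-tris(methoxymethoxy)phenyl]octadeca-6,10,15-trien-12-yn-1-one F13. HCl in MeOH removes the acetals to give (6Z,9R,10E,15Z)-9-hydroxy-1-(2,4,6-trihydroxyphenyl)octadeca-6,10,15-trien-12-yn-1-one F14, and zinc activated with Cu(OAc)2 and AgNO3 in MeOH/H2O reduces the conjugated alkyne of F14 to the Z alkene, giving 31.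

## Further compounds

F1 | step 7 | 3-(trimethylsilyl)propynal | C[Si](C)(C)C#CC=O
F2 | step 7 | (E)-5-(trimethylsilyl)pent-2-en-4-ynal | C[Si](C)(C)C#C/C=C/C=O
F3 | step 7 | (R,E)-3-hydroxy-1-[(S)-4-isopropyl-2-thioxothiazolidin-3-yl]-7-(trimethylsilyl)hept-4-en-6-yn-1-one | C[Si](C)(C)C#C/C=C/[C@H](O)CC(=O)N1[C@@H](C(C)C)CSC1=S
F4 | step 7 | methyl (R,E)-3-hydroxy-7-(trimethylsilyl)hept-4-en-6-ynoate | C[Si](C)(C)C#C/C=C/[C@H](O)CC(=O)OC
F5 | step 5 | racemic (E)-1-[(4-methoxybenzyl)oxy]-5-(trimethylsilyl)pent-1-en-4-yn-3-ol | OC(/C=C/OCc1ccc(OC)cc1)C#C[Si](C)(C)C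
F6 | step 5 | (R,E)-1-[(4-methoxybenzyl)oxy]-5-(trimethylsilyl)pent-1-en-4-yn-3-yl acetate | CC(=O)O[C@H](/C=C/OCc1ccc(OC)cc1)C#C[Si](C)(C)C
F7 | step 17 | 1,3,5-tris(allyloxy)benzene | C=CCOc1cc(OCC=C)cc(OCC=C)c1
F8 | step 17 | 2-bromo-1,3,5-tris(allyloxy)benzene | C=CCOc1cc(OCC=C)c(Br)c(OCC=C)c1
F9 | step 17 | 2,4,6-tris(allyloxy)phenyllithium | [Li]c1c(OCC=C)cc(OCC=C)cc1OCC=C
F10 | step 17 | (6Z,9R,10E)-9-hydroxy-1-[2,4,6-tris(allyloxy)phenyl]-13-(trimethylsilyl)trideca-6,10-dien-12-yn-1-one | C[Si](C)(C)C#C/C=C/[C@H](O)C/C=C\CCCCC(=O)c1c(OCC=C)cc(OCC=C)cc1OCC=C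
F11 | step 17 | (6Z,9R,10E)-9-hydroxy-1-[2,4,6-tris(allyloxy)phenyl]trideca-6,10-dien-12-yn-1-one | C#C/C=C/[C@H](O)C/C=C\CCCCC(=O)c1c(OCC=C)cc(OCC=C)cc1OCC=C
F12 | step 17 | (6Z,9R,10E)-9-hydroxy-1-[2,4,6-tris(allyloxy)phenyl]octadeca-6,10-dien-12,15-diyn-1-one | CCC#CCC#C/C=C/[C@H](O)C/C=C\CCCCC(=O)c1c(OCC=C)cc(OCC=C)cc1OCC=C
F13 | step 18 | (6Z,9R,10E,15Z)-9-hydroxy-1-[2,4,6-tris(methoxymethoxy)phenyl]octadeca-6,10,15-trien-12-yn-1-one | CC/C=C\CC#C/C=C/[C@H](O)C/C=C\CCCCC(=O)c1c(OCOC)cc(OCOC)cc1OCOC
F14 | step 18 | (6Z,9R,10E,15Z)-9-hydroxy-1-(2,4,6-trihydroxyphenyl)octadeca-6,10,15-trien-12-yn-1-one | CC/C=C\CC#C/C=C/[C@H](O)C/C=C\CCCCC(=O)c1c(O)cc(O)cc1O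
A1 | alternative 1 | (6Z,9R,10E,12Z,15Z)-9-(tert-butyldimethylsilyloxy)-1-(2,4,6-trihydroxyphenyl)octadeca-6,10,12,15-tetraen-1-one | CC/C=C\C/C=C\C=C\[C@H](O[Si](C)(C)C(C)(C)C)C/C=C\CCCCC(=O)c1c(O)cc(O)cc1O
A2 | alternative 1 | methyl (12Z,15R,16E,18Z,21Z)-15-(tert-butyldimethylsilyloxy)-3,5,7-trioxotetracosa-12,16,18,21-tetraenoate | CC/C=C\C/C=C\C=C\[C@H](O[Si](C)(C)C(C)(C)C)C/C=C\CCCCC(=O)CC(=O)CC(=O)CC(=O)OC
A3 | alternative 2 | (R,Z)-10-{[(4-methoxybenzyl)oxy]methyl}-3,4,5,6,9,10-hexahydro-2H-oxecin-2-one | O=C1CCCC/C=C\C[C@H](COCc2ccc(OC)cc2)O1
A4 | alternative 2 | (R)-1-[(4-methoxybenzyl)oxy]pent-4-en-2-yl hept-6-enoate | C=CC[C@H](COCc1ccc(OC)cc1)OC(=O)CCCCC=C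
A5 | alternative 3 | methyl (6Z,9R,10E)-9-(tert-butyldimethylsilyloxy)octadeca-6,10-dien-12,15-diynoate | CCC#CCC#C/C=C/[C@H](O[Si](C)(C)C(C)(C)C)C/C=C\CCCCC(=O)OC
A6 | alternative 3 | methyl (6Z,9R,10E)-9-(tert-butyldimethylsilyloxy)-11-iodoundeca-6,10-dienoate | I/C=C/[C@H](O[Si](C)(C)C(C)(C)C)C/C=C\CCCCC(=O)OC
A7 | alternative 3 | hepta-1,4-diyne | C#CCC#CCC
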